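## The problem

The target is a C50 carotenoid. An all-E nonaene chain (C7 to C7', methyl groups at C9, C13, C13' and C9') links two different 2-substituted ε-type cyclohexene end rings. The left ring carries a 3-methylbut-2-enyl group at C2 and the right ring an (E)-4-hydroxy-3-methylbut-2-enyl group at C2'. No ring is fused or bridged and each ring hangs on the chain through an sp3 carbon (C6, C6'), so this is a chain-assembly problem with two unlike ends that must be attached one after the other. There are four stereocentres in two remote pairs: C2/C6 are cis (2S,6R) in the left ring and C2'/C6' are trans (2'R,6'S) in the right ring. C2 and C2' have the same spatial sense, so one enantioselective event can serve both rings, but C6 and C6' must then be set in opposite relative senses. The pairs cannot influence each other across eighteen sp2 carbons; within a ring, C2 can bias the reduction of a C4 ketone, and a C4–O bond can hand its configuration to C6 by a suprafacial 1,3-shift. C6–H is allylic to C4=C5 and would be α to any C7 carbonyl, so ring aldehydes would epimerise or slip into conjugation; the polyene is sensitive to light, acid and oxygen, and the prenyl-type alkenes and the allylic alcohol restrict oxidants and acids. The enabling feature is that C8 to C8', with four methyl groups and seven E double bonds, is the centrosymmetric C20 dialdehyde crocetindial once the two disubstituted bonds C7=C8 and C7'=C8' are cut, and these are the only bonds joining the rings to the chain.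

## Retrosynthesis

**36 ⇐ 35.** Only the O–Si bond is cut. The single hydroxyl is masked as a tert-butyldimethylsilyl ether through all steps that use strong base or a Mitsunobu reagent. The forward step needs only a fluoride source that leaves the polyene alone.

**35 ⇐ 17 + 31 + 30.** The C7=C8 and C7'=C8' double bonds are cut. The neighbouring cuts at C11=C12/C11'=C12' (C20 + C10 + C20) or at C15=C15' would require each ring to be extended first through intermediates that are carbonyl-substituted at C7, with the C6 stereocentre exposed. The chosen cut leaves the whole chain as the purchasable dialdehyde 31 and the rings as C15 sulfones 17 and 30. The nucleophile sits on the ring side, so C6 is never α to a carbonyl. The forward reaction must be E-selective at two disubstituted alkenes, must stop cleanly at the mono-adduct 33 in its first stage, and must not disturb C6/C6'.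

**17 ⇐ 16 ⇐ 14 + 15; 30 ⇐ 29 ⇐ 28 + 15.** The C7–S bonds are cut after lowering the sulfur oxidation level. Thiol 15 is attached to the primary alcohols 14 and 28 and the sulfides 16 and 29 are oxidised. Setting the sulfone up from an alcohol keeps C7 at an oxidation level that cannot enolise towards C6. The oxidant must prefer sulfur to the trisubstituted alkenes.

**14 ⇐ 12; 28 ⇐ 26.** The C6–C7 bond is cut. It is formed by [2,3]-sigmatropic shift of a stannylmethyl ether on the C4 oxygen, which moves the ring alkene from C5=C6 to C4=C5 and delivers C7 to the face that held the C4–O bond. Direct alkylation at C6 would give no handle on configuration; the rearrangement reduces the C6 problem to the choice between two C4 carbinol epimers. The cis ether 12 gives the cis ring and the trans ether 26 the trans ring.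

**12 ⇐ 11 ⇐ 10 ⇐ 8; 26 ⇐ 25 ⇐ 24 ⇐ 23 ⇐ 22 ⇐ 20.** The side-chain double bonds are cut to the aldehydes 11 and 23. These go back through the alcohols 10 and 22 to the vinyl compounds 8 and 20. A vinyl group is the two-carbon handle that can be introduced enantioselectively at C2. An isopropylidene ylide completes the left chain. A stabilised α-methyl ylide, reduction and silylation give the (E)-allylic silyl ether of the right chain. The stannylmethyl ether doubles as protection for the C4 oxygen during these steps.

**8 ⇐ 6 + 7; 20 ⇐ 19 + 7; 19 ⇐ 18 ⇐ 6; 6 ⇐ 5.** The O–CH2Sn bonds are cut to the epimeric allylic alcohols 6 (cis) and 19 (trans) and stannane 7. The cis alcohol 6 comes from substrate-controlled 1,2-reduction of enone 5. The trans alcohol 19 comes from 6 by inversion through ester 18. One intermediate therefore feeds both rings and the route branches only at 6.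

**5 ⇐ 4.** The C2–vinyl bond is cut: asymmetric conjugate addition to the unsubstituted enone half of the cross-conjugated dienone 4. Adding the vinyl group to 1 itself would leave a 3-substituted cyclohexanone that has to be methylated and dehydrogenated at the α-carbon remote from the new centre, between two methylene groups that a base does not tell apart. In 4 the methyl group, the C4 carbonyl and the C5=C6 double bond are already in place and the addition creates the only stereocentre.

**4 ⇐ 3 ⇐ 1.** The C5=C6 double bond (dehydrogenation) and the C5–CH3 bond (kinetic enolate methylation) are cut back to commercial enone 1, whose quaternary carbon becomes C1 of both rings.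

## Roads not taken

**Alternative 1:** The cut runs through the ring at C2–C3 and C5–C6. A three-carbon oxyallyl cation, generated reductively from tetrabromoacetone A1, would add across the termini of 5,5-dimethylcyclopentadiene A2 and give, after loss of the bromines, the meso bicyclic ketone A3.
- Merits: one step fixes the ring, the gem-dimethyl carbon (the one-carbon bridge), a C4 ketone placed for the C5 methyl and the C4=C5 bond, and two carbon substituents at C2 and C6 that are cis by topology once the etheno bridge is cleaved.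
- Weak points: A3 is achiral, so a desymmetrisation must distinguish both its two α-carbons and the two bridge-derived carbons. One of these must become C7 and the other the first side-chain carbon, which arrives one carbon short for direct olefination. Only the cis ring is served; the trans ring would need epimerisation at C6 through a carbonyl compound that can also slip into conjugation. A2 is not an article of commerce, and the cation must approach a diene face flanked by a methyl group.
- Comparison: A3 is better in one respect. Its 2,6-cis relation is guaranteed by the bicycle, whereas the chosen plan relies on the suprafacial course of step 9 through a crowded conformer. Against this the chosen plan sets one enantioenriched intermediate (6) that supplies both diastereomeric rings by a single inversion, with no desymmetrisation.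

**Alternative 2:** The cut is C1–C6. The isopropenyl group of the open-chain trienone A5, derived from (R)-limonene A4 (whose stereocentre becomes C2), would be protonated to the C1 cation. C6 of the 5E double bond attacks and a proton leaves C4, giving the 2-substituted α-ionone A6.
- Merits: chirality comes from the pool with no asymmetric catalysis. One bond formation delivers the ring, the gem-dimethyl group, the C5 methyl, the C4=C5 bond and C7–C9 with the E C7=C8 bond already in place. The pivaloyloxyethyl handle has the right length.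
- Weak points: the C6 configuration rests on a conformational preference in a cationic cyclisation that must also choose where the proton leaves, and acid can move the product alkene into conjugation, erasing C6. Only the cis ring results. The ionone ketone commits the rest to stepwise chain extension with two different end pieces on a central unit, which means more linear polyene steps.
- Comparison: A6 is ahead on starting-material cost and on how much skeleton one step delivers. The chosen plan sets against it a stereospecific transfer of configuration to C6, access to both cis and trans rings from 6, and the polyene introduced last as one commercial C20 piece.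

**Alternative 3:** The cuts are C1–C2 and C5=C6 of the ring. An amine-catalysed Michael addition of isobutyraldehyde A7 to the acyclic enone A8, followed by intramolecular aldol condensation, would give cyclohexenone A9. This is the same enone type as 5, with a protected hydroxyethyl group in place of vinyl.
- Merits: for the later steps A9 is a better intermediate than 5. Its side-chain handle is already at the alcohol oxidation level, so steps 6 and 15 would disappear. The ring comes from acyclic materials without organometallic reagents, and everything after could follow the chosen route.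
- Weak points: the Michael step must join a fully substituted enamine carbon to a β-substituted acyclic enone, forming a quaternary carbon next to the new stereocentre. Reactivity and enantioface control are both uncertain for this hindered pairing, and reversal of the addition can erode the enantiomeric purity.
- Comparison: if the annulation gave A9 in high enantiomeric purity, this road would be about one step shorter per ring and equal in every later respect. The chosen plan prefers conjugate addition to 4 because carbometallation of a cyclic enone has close analogy for the same stereocentre; the price is the hydroboration–oxidation pair.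

Key step: step 23

Assumption: the configuration is taken as drawn, 2,6-cis (2S,6R) in the prenyl ring and 2',6'-trans (2'R,6'S) in the hydroxyprenyl ring. Positions in the text carry carotenoid numbers; names carry substitutive locants.

## Steps

Step 1
Reactants: 1 4,4-dimethylcyclohex-2-en-1-one
Product: 3 (±)-4,4,6-trimethylcyclohex-2-en-1-one, via lithium dienolate 2 (not isolated)
Conditions: LiN(i-Pr)2, THF, −78 °C; MeI, −78 → 0 °C
Reagents that add atoms: iodomethane, CI
Why: Kinetic deprotonation can occur only at C6 because C4 is quaternary, and the cross-conjugated dienolate is C-methylated (α'-alkylation of a cyclohexenone). The new centre is racemic and becomes sp2 in step 2.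

Step 2
Reactants: 3 (±)-4,4,6-trimethylcyclohex-2-en-1-one
Product: 4 2,4,4-trimethylcyclohexa-2,5-dien-1-one
Conditions: IBX (2.5 equiv), DMSO, 75 °C
Reagents that add atoms: none
Why: IBX dehydrogenation of a ketone through its enol. Only the C5–C6 pair carries the hydrogens required, and the quaternary C4 blocks aromatisation, so the cross-conjugated dienone is the end point.

Step 3
Reactants: 4 2,4,4-trimethylcyclohexa-2,5-dien-1-one
Product: 5 (5R)-5-ethenyl-2,4,4-trimethylcyclohex-2-en-1-one
Conditions: CH2=CHBF3K (2 equiv), [Rh(cod)2]BF4 (3 mol %), (R)-BINAP (3.3 mol %), toluene/H2O (10:1), 100 °C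
Reagents that add atoms: potassium vinyltrifluoroborate, C=C[B-](F)(F)F.[K+]
Why: Rhodium-catalysed asymmetric conjugate addition of an alkenylboron reagent to a cyclic enone (Hayashi–Miyaura type). The α-unsubstituted C5=C6 half reacts in preference to the α-methylated half, and the product enone is too hindered to add again. The ligand sets C5; (R)-BINAP is expected to give (5R) by analogy with the sense for cyclohex-2-enone, to be confirmed by correlation.

Step 4
Reactants: 5 (5R)-5-ethenyl-2,4,4-trimethylcyclohex-2-en-1-one
Product: 6 (1R,5R)-5-ethenyl-2,4,4-trimethylcyclohex-2-en-1-ol (1,5-cis)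
Conditions: NaBH4, CeCl3·7H2O, MeOH, −78 → −20 °C
Reagents that add atoms: none
Why: Luche 1,2-reduction. Hydride enters C1 on the face opposite the C5 vinyl group (axial attack on the half-chair, as in carvone to cis-carveol), so the hydroxyl ends up cis to the vinyl group.

Step 5
Reactants: 6 (1R,5R)-5-ethenyl-2,4,4-trimethylcyclohex-2-en-1-ol; 7 tributyl(iodomethyl)stannane
Product: 8 tributyl({[(1R,5R)-5-ethenyl-2,4,4-trimethylcyclohex-2-en-1-yl]oxy}methyl)stannane
Conditions: KH, 18-crown-6 (cat.), THF, 0 °C → rt
Reagents that add atoms: none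
Why: Williamson etherification with an unhindered primary iodide; the C–O bond of the carbinol is untouched, so configuration is retained. The ether is the rearrangement precursor and protects the oxygen meanwhile.

Step 6
Reactants: 8 tributyl({[(1R,5R)-5-ethenyl-2,4,4-trimethylcyclohex-2-en-1-yl]oxy}methyl)stannane
Product: 10 2-[(1S,5R)-2,2,4-trimethyl-5-[(tributylstannyl)methoxy]cyclohex-3-en-1-yl]ethan-1-ol, via alkylborane 9 (not isolated)
Conditions: 9-BBN–H, THF, 0 °C → rt; then NaOH, H2O2, H2O, 0 °C → rt
Reagents that add atoms: hydrogen peroxide, OO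
Why: Hydroboration–oxidation. The hindered borane adds anti-Markovnikov to the monosubstituted vinyl group and ignores the trisubstituted ring alkene. The tetraalkylstannane is inert to alkaline peroxide.

Step 7
Reactants: 10 2-[(1S,5R)-2,2,4-trimethyl-5-[(tributylstannyl)methoxy]cyclohex-3-en-1-yl]ethan-1-ol
Product: 11 2-[(1R,5R)-2,2,4-trimethyl-5-[(tributylstannyl)methoxy]cyclohex-3-en-1-yl]acetaldehyde
Conditions: Dess–Martin periodinane, NaHCO3, CH2Cl2, 0 °C → rt
Reagents that add atoms: none
Why: Dess–Martin oxidation of a primary alcohol under buffered, non-acidic conditions that spare the stannane and the allylic ether. The aldehyde α-carbon is a methylene, so nothing can epimerise.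

Step 8
Reactants: 11 2-[(1R,5R)-2,2,4-trimethyl-5-[(tributylstannyl)methoxy]cyclohex-3-en-1-yl]acetaldehyde
Product: 12 tributyl({[(1R,5S)-2,4,4-trimethyl-5-(3-methylbut-2-en-1-yl)cyclohex-2-en-1-yl]oxy}methyl)stannane
Conditions: i-PrPPh3I (1.3 equiv), n-BuLi (1.2 equiv), THF, 0 °C; then 11, −78 °C → rt
Reagents that add atoms: isopropyltriphenylphosphonium iodide, CC(C)[P+](c1ccccc1)(c1ccccc1)c1ccccc1.[I-]
Why: Wittig olefination with the non-stabilised isopropylidene ylide gives the prenyl alkene, which has no geometrical isomers. The phosphonium salt is kept in excess over n-BuLi so that no free alkyllithium reaches the C–Sn bond.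

Step 9
Reactants: 12 tributyl({[(1R,5S)-2,4,4-trimethyl-5-(3-methylbut-2-en-1-yl)cyclohex-2-en-1-yl]oxy}methyl)stannane
Product: 14 [(1R,5S)-2,6,6-trimethyl-5-(3-methylbut-2-en-1-yl)cyclohex-2-en-1-yl]methanol, via lithiomethyl ether 13 (not isolated)
Conditions: n-BuLi (1.3 equiv), THF, −78 → −20 °C
Reagents that add atoms: none
Why: Wittig–Still [2,3]-sigmatropic rearrangement. Tin–lithium exchange gives the α-alkoxy carbanion, which shifts suprafacially through a five-membered envelope transition state. C7 is delivered to C6 on the face that carried the C4–O bond while the alkene moves to C4=C5, so the 1,5-cis ether gives the 2,6-cis ring with C6 set by the carbinol.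

Step 10
Reactants: 14 [(1R,5S)-2,6,6-trimethyl-5-(3-methylbut-2-en-1-yl)cyclohex-2-en-1-yl]methanol; 15 1-phenyl-1H-tetrazole-5-thiol
Product: 16 1-phenyl-5-({[(1R,5S)-2,6,6-trimethyl-5-(3-methylbut-2-en-1-yl)cyclohex-2-en-1-yl]methyl}sulfanyl)-1H-tetrazole
Conditions: PPh3, DIAD, THF, 0 °C → rt
Reagents that add atoms: none
Why: Mitsunobu thioetherification of a primary alcohol with an acidic heteroaryl thiol. Substitution is at C7 only, so no stereocentre is involved.

Step 11
Reactants: 16 1-phenyl-5-({[(1R,5S)-2,6,6-trimethyl-5-(3-methylbut-2-en-1-yl)cyclohex-2-en-1-yl]methyl}sulfanyl)-1H-tetrazole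
Product: 17 1-phenyl-5-({[(1R,5S)-2,6,6-trimethyl-5-(3-methylbut-2-en-1-yl)cyclohex-2-en-1-yl]methyl}sulfonyl)-1H-tetrazole (left sulfone)
Conditions: (NH4)6Mo7O24·4H2O (0.2 equiv), 30% H2O2, EtOH, 0 °C → rt
Reagents that add atoms: hydrogen peroxide, OO
Why: Molybdate-catalysed peroxide oxidation of sulfide to sulfone. The peroxomolybdate oxidises sulfur much faster than trisubstituted alkenes that lack a free allylic hydroxyl.

Step 12
Reactants: 6 (1R,5R)-5-ethenyl-2,4,4-trimethylcyclohex-2-en-1-ol
Product: 18 (1S,5R)-5-ethenyl-2,4,4-trimethylcyclohex-2-en-1-yl 4-nitrobenzoate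
Conditions: 4-O2NC6H4CO2H, PPh3, DIAD, toluene, 0 °C → rt
Reagents that add atoms: 4-nitrobenzoic acid, O=C(O)c1ccc(cc1)[N+](=O)[O-]
Why: Mitsunobu esterification with inversion (SN2 on the alkoxyphosphonium ion, as in cis- to trans-carveol), giving the 1,5-trans ester. Attack at the γ-carbon is disfavoured because that carbon is flanked by the quaternary centre.

Step 13
Reactants: 18 (1S,5R)-5-ethenyl-2,4,4-trimethylcyclohex-2-en-1-yl 4-nitrobenzoate
Product: 19 (1S,5R)-5-ethenyl-2,4,4-trimethylcyclohex-2-en-1-ol (1,5-trans)
Conditions: K2CO3 (0.2 equiv), MeOH, rt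
Reagents that add atoms: none
Why: Methanolysis of an activated aryl ester by acyl–oxygen cleavage, so the inverted carbinol configuration is kept.

Step 14
Reactants: 19 (1S,5R)-5-ethenyl-2,4,4-trimethylcyclohex-2-en-1-ol; 7 tributyl(iodomethyl)stannane
Product: 20 tributyl({[(1S,5R)-5-ethenyl-2,4,4-trimethylcyclohex-2-en-1-yl]oxy}methyl)stannane
Conditions: KH, 18-crown-6 (cat.), THF, 0 °C → rt
Reagents that add atoms: none
Why: Williamson etherification as in step 5, with retention at the carbinol carbon.

Step 15
Reactants: 20 tributyl({[(1S,5R)-5-ethenyl-2,4,4-trimethylcyclohex-2-en-1-yl]oxy}methyl)stannane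
Product: 22 2-[(1S,5S)-2,2,4-trimethyl-5-[(tributylstannyl)methoxy]cyclohex-3-en-1-yl]ethan-1-ol, via alkylborane 21 (not isolated)
Conditions: 9-BBN–H, THF, 0 °C → rt; then NaOH, H2O2, H2O, 0 °C → rt
Reagents that add atoms: hydrogen peroxide, OO
Why: Hydroboration–oxidation as in step 6, selective for the vinyl group over the ring alkene.

Step 16
Reactants: 22 2-[(1S,5S)-2,2,4-trimethyl-5-[(tributylstannyl)methoxy]cyclohex-3-en-1-yl]ethan-1-ol
Product: 23 2-[(1R,5S)-2,2,4-trimethyl-5-[(tributylstannyl)methoxy]cyclohex-3-en-1-yl]acetaldehyde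
Conditions: Dess–Martin periodinane, NaHCO3, CH2Cl2, 0 °C → rt
Reagents that add atoms: none
Why: Dess–Martin oxidation as in step 7.

Step 17
Reactants: 23 2-[(1R,5S)-2,2,4-trimethyl-5-[(tributylstannyl)methoxy]cyclohex-3-en-1-yl]acetaldehyde
Product: 24 ethyl (2E)-2-methyl-4-[(1S,5S)-2,2,4-trimethyl-5-[(tributylstannyl)methoxy]cyclohex-3-en-1-yl]but-2-enoate
Conditions: Ph3P=C(Me)CO2Et, CH2Cl2, rt
Reagents that add atoms: ethyl 2-(triphenylphosphoranylidene)propanoate, CCOC(=O)C(C)=P(c1ccccc1)(c1ccccc1)c1ccccc1
Why: Wittig olefination with a stabilised α-methyl ylide; reversible oxaphosphetane formation favours the (E)-trisubstituted enoate, which is the geometry of the side chain.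

Step 18
Reactants: 24 ethyl (2E)-2-methyl-4-[(1S,5S)-2,2,4-trimethyl-5-[(tributylstannyl)methoxy]cyclohex-3-en-1-yl]but-2-enoate
Product: 25 (2E)-2-methyl-4-[(1S,5S)-2,2,4-trimethyl-5-[(tributylstannyl)methoxy]cyclohex-3-en-1-yl]but-2-en-1-ol
Conditions: i-Bu2AlH (2.2 equiv), CH2Cl2, −78 °C
Reagents that add atoms: none
Why: 1,2-Reduction of an α,β-unsaturated ester to the allylic alcohol by the aluminium hydride. The double-bond geometry and the stannane are unaffected.

Step 19
Reactants: 25 (2E)-2-methyl-4-[(1S,5S)-2,2,4-trimethyl-5-[(tributylstannyl)methoxy]cyclohex-3-en-1-yl]but-2-en-1-ol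
Product: 26 tert-butyl(dimethyl){[(2E)-2-methyl-4-[(1S,5S)-2,2,4-trimethyl-5-[(tributylstannyl)methoxy]cyclohex-3-en-1-yl]but-2-en-1-yl]oxy}silane
Conditions: TBSCl, imidazole, CH2Cl2, rt
Reagents that add atoms: tert-butyl(chloro)dimethylsilane, CC(C)(C)[Si](C)(C)Cl
Why: Silylation of a primary allylic alcohol. The silyl ether tolerates n-BuLi at low temperature, Mitsunobu reagents, peroxomolybdate and KN(SiMe3)2, and is removed by fluoride at the end.

Step 20
Reactants: 26 tert-butyl(dimethyl){[(2E)-2-methyl-4-[(1S,5S)-2,2,4-trimethyl-5-[(tributylstannyl)methoxy]cyclohex-3-en-1-yl]but-2-en-1-yl]oxy}silane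
Product: 28 {(1S,5R)-5-[(2E)-4-{[tert-butyl(dimethyl)silyl]oxy}-3-methylbut-2-en-1-yl]-2,6,6-trimethylcyclohex-2-en-1-yl}methanol, via lithiomethyl ether 27 (not isolated)
Conditions: n-BuLi (1.3 equiv), THF, −78 → −20 °C
Reagents that add atoms: none
Why: Wittig–Still [2,3]-rearrangement as in step 9. In the trans ether the C–O bond is pseudoaxial while the side chain stays equatorial, and C7' is delivered to the face opposite the side chain, giving the 2',6'-trans ring.

Step 21
Reactants: 28 {(1S,5R)-5-[(2E)-4-{[tert-butyl(dimethyl)silyl]oxy}-3-methylbut-2-en-1-yl]-2,6,6-trimethylcyclohex-2-en-1-yl}methanol; 15 1-phenyl-1H-tetrazole-5-thiol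
Product: 29 5-({[(1S,5R)-5-[(2E)-4-{[tert-butyl(dimethyl)silyl]oxy}-3-methylbut-2-en-1-yl]-2,6,6-trimethylcyclohex-2-en-1-yl]methyl}sulfanyl)-1-phenyl-1H-tetrazole
Conditions: PPh3, DIAD, THF, 0 °C → rt
Reagents that add atoms: none
Why: Mitsunobu thioetherification as in step 10; the only free hydroxyl is the one at C7'.

Step 22
Reactants: 29 5-({[(1S,5R)-5-[(2E)-4-{[tert-butyl(dimethyl)silyl]oxy}-3-methylbut-2-en-1-yl]-2,6,6-trimethylcyclohex-2-en-1-yl]methyl}sulfanyl)-1-phenyl-1H-tetrazole
Product: 30 5-({[(1S,5R)-5-[(2E)-4-{[tert-butyl(dimethyl)silyl]oxy}-3-methylbut-2-en-1-yl]-2,6,6-trimethylcyclohex-2-en-1-yl]methyl}sulfonyl)-1-phenyl-1H-tetrazole (right sulfone)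
Conditions: (NH4)6Mo7O24·4H2O (0.2 equiv), 30% H2O2, EtOH, 0 °C → rt
Reagents that add atoms: hydrogen peroxide, OO
Why: Molybdate-catalysed sulfide-to-sulfone oxidation as in step 11. The allylic oxygen is silylated, so the side-chain alkene is not activated towards epoxidation.

Step 23
Reactants: 17 left sulfone; 31 crocetindial, (2E,4E,6E,8E,10E,12E,14E)-2,6,11,15-tetramethylhexadeca-2,4,6,8,10,12,14-heptaenedial; 30 right sulfone
Product: 35 tert-butyldimethylsilyl ether of the target (all-E), via potassium salt of metallated left sulfone 32 (not isolated), via C30 aldehyde 33 (not isolated), via potassium salt of metallated right sulfone 34 (not isolated)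
Conditions: 17, KN(SiMe3)2, THF, −78 °C, then added to 31 (3 equiv), THF, −78 → 0 °C; aqueous quench, silica plug (excess 31 recovered), crude 33 used directly; 30 (1.3 equiv), KN(SiMe3)2, THF, −78 °C, then crude 33, −78 °C → rt; dark, Ar
Reagents that add atoms: none
Why: Each sulfone is deprotonated at C7, a position not conjugated with the ring alkene; the carbanion adds 1,2 to an aldehyde group, the alkoxide attacks the tetrazole carbon (Smiles transfer of the heteroaryl from sulfur to oxygen), and loss of SO2 and the tetrazolone gives the alkene. This is the Julia–Kocienski olefination, and the closest known case is the olefination of conjugated polyene aldehydes with alkyl 1-phenyltetrazolyl sulfones. No ring is closed and no stereocentre is created; C7=C8 and C7'=C8' are formed one after the other. Mono-olefination is secured by inverse addition of 32 to three equivalents of 31; the remaining aldehyde of 33 has lost its acceptor partner at the far chain end and should be slightly less electrophilic, and the excess 31 is far more polar and stays on silica. E geometry is favoured by the β-branched sulfones and the potassium counter-ion in THF. The new double bonds are conjugated with the chain, so a 7Z or 7'Z isomer can be brought to all-E by a trace of I2 in daylight. C6–H and C6'–H are not acidified by the sulfonyl group, so both ring configurations are carried through, and the silyl ether is inert to the base.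

Step 24
Reactants: 35 tert-butyldimethylsilyl ether of the target
Product: 36 target, (2S,6R,2'R,6'S)-2-(3-methylbut-2-en-1-yl)-2'-[(2E)-4-hydroxy-3-methylbut-2-en-1-yl]-ε,ε-carotene (all-E)
Conditions: Bu4NF, THF, 0 °C → rt, dark, Ar
Reagents that add atoms: none
Why: Fluoride cleavage of a primary silyl ether under near-neutral conditions that neither isomerise the polyene nor move the ring double bonds into conjugation.

## Compound list

1 | 4,4-dimethylcyclohex-2-en-1-one | CC1(C)CCC(=O)C=C1 | starting material
2 | lithium 4,4-dimethylcyclohexa-1,5-dien-1-olate | [Li]OC1=CCC(C)(C)C=C1 | intermediate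
3 | (±)-4,4,6-trimethylcyclohex-2-en-1-one | CC1CC(C)(C)C=CC1=O | intermediate
4 | 2,4,4-trimethylcyclohexa-2,5-dien-1-one | CC1=CC(C)(C)C=CC1=O | intermediate
5 | (5R)-5-ethenyl-2,4,4-trimethylcyclohex-2-en-1-one | C=C[C@H]1CC(=O)C(C)=CC1(C)C | intermediate
6 | (1R,5R)-5-ethenyl-2,4,4-trimethylcyclohex-2-en-1-ol (cis) | C=C[C@H]1C[C@@H](O)C(C)=CC1(C)C | intermediate
7 | tributyl(iodomethyl)stannane | CCCC[Sn](CI)(CCCC)CCCC | starting material
8 | tributyl({[(1R,5R)-5-ethenyl-2,4,4-trimethylcyclohex-2-en-1-yl]oxy}methyl)stannane | C=C[C@H]1C[C@@H](OC[Sn](CCCC)(CCCC)CCCC)C(C)=CC1(C)C | intermediate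
9 | 9-{2-[(1S,5R)-2,2,4-trimethyl-5-[(tributylstannyl)methoxy]cyclohex-3-en-1-yl]ethyl}-9-borabicyclo[3.3.1]nonane | C(C[C@H]1C[C@@H](OC[Sn](CCCC)(CCCC)CCCC)C(C)=CC1(C)C)B1C2CCCC1CCC2 | intermediate
10 | 2-[(1S,5R)-2,2,4-trimethyl-5-[(tributylstannyl)methoxy]cyclohex-3-en-1-yl]ethan-1-ol | OCC[C@H]1C[C@@H](OC[Sn](CCCC)(CCCC)CCCC)C(C)=CC1(C)C | intermediate
11 | 2-[(1R,5R)-2,2,4-trimethyl-5-[(tributylstannyl)methoxy]cyclohex-3-en-1-yl]acetaldehyde | O=CC[C@H]1C[C@@H](OC[Sn](CCCC)(CCCC)CCCC)C(C)=CC1(C)C | intermediate
12 | tributyl({[(1R,5S)-2,4,4-trimethyl-5-(3-methylbut-2-en-1-yl)cyclohex-2-en-1-yl]oxy}methyl)stannane | CC(C)=CC[C@H]1C[C@@H](OC[Sn](CCCC)(CCCC)CCCC)C(C)=CC1(C)C | intermediate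
13 | ({[(1R,5S)-2,4,4-trimethyl-5-(3-methylbut-2-en-1-yl)cyclohex-2-en-1-yl]oxy}methyl)lithium | CC(C)=CC[C@H]1C[C@@H](OC[Li])C(C)=CC1(C)C | intermediate
14 | [(1R,5S)-2,6,6-trimethyl-5-(3-methylbut-2-en-1-yl)cyclohex-2-en-1-yl]methanol (2,6-cis in carotenoid numbering) | CC(C)=CC[C@H]1CC=C(C)[C@@H](CO)C1(C)C | intermediate
15 | 1-phenyl-1H-tetrazole-5-thiol | Sc1nnnn1-c1ccccc1 | starting material
16 | 1-phenyl-5-({[(1R,5S)-2,6,6-trimethyl-5-(3-methylbut-2-en-1-yl)cyclohex-2-en-1-yl]methyl}sulfanyl)-1H-tetrazole | CC(C)=CC[C@H]1CC=C(C)[C@@H](CSc2nnnn2-c2ccccc2)C1(C)C | intermediate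
17 | 1-phenyl-5-({[(1R,5S)-2,6,6-trimethyl-5-(3-methylbut-2-en-1-yl)cyclohex-2-en-1-yl]methyl}sulfonyl)-1H-tetrazole (left sulfone) | CC(C)=CC[C@H]1CC=C(C)[C@@H](CS(=O)(=O)c2nnnn2-c2ccccc2)C1(C)C | intermediate
18 | (1S,5R)-5-ethenyl-2,4,4-trimethylcyclohex-2-en-1-yl 4-nitrobenzoate | C=C[C@H]1C[C@H](OC(=O)c2ccc(cc2)[N+](=O)[O-])C(C)=CC1(C)C | intermediate
19 | (1S,5R)-5-ethenyl-2,4,4-trimethylcyclohex-2-en-1-ol (trans) | C=C[C@H]1C[C@H](O)C(C)=CC1(C)C | intermediate
20 | tributyl({[(1S,5R)-5-ethenyl-2,4,4-trimethylcyclohex-2-en-1-yl]oxy}methyl)stannane | C=C[C@H]1C[C@H](OC[Sn](CCCC)(CCCC)CCCC)C(C)=CC1(C)C | intermediate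
21 | 9-{2-[(1S,5S)-2,2,4-trimethyl-5-[(tributylstannyl)methoxy]cyclohex-3-en-1-yl]ethyl}-9-borabicyclo[3.3.1]nonane | C(C[C@H]1C[C@H](OC[Sn](CCCC)(CCCC)CCCC)C(C)=CC1(C)C)B1C2CCCC1CCC2 | intermediate
22 | 2-[(1S,5S)-2,2,4-trimethyl-5-[(tributylstannyl)methoxy]cyclohex-3-en-1-yl]ethan-1-ol | OCC[C@H]1C[C@H](OC[Sn](CCCC)(CCCC)CCCC)C(C)=CC1(C)C | intermediate
23 | 2-[(1R,5S)-2,2,4-trimethyl-5-[(tributylstannyl)methoxy]cyclohex-3-en-1-yl]acetaldehyde | O=CC[C@H]1C[C@H](OC[Sn](CCCC)(CCCC)CCCC)C(C)=CC1(C)C | intermediate
24 | ethyl (2E)-2-methyl-4-[(1S,5S)-2,2,4-trimethyl-5-[(tributylstannyl)methoxy]cyclohex-3-en-1-yl]but-2-enoate | CCOC(=O)/C(C)=C/C[C@H]1C[C@H](OC[Sn](CCCC)(CCCC)CCCC)C(C)=CC1(C)C | intermediate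
25 | (2E)-2-methyl-4-[(1S,5S)-2,2,4-trimethyl-5-[(tributylstannyl)methoxy]cyclohex-3-en-1-yl]but-2-en-1-ol | OC/C(C)=C/C[C@H]1C[C@H](OC[Sn](CCCC)(CCCC)CCCC)C(C)=CC1(C)C | intermediate
26 | tert-butyl(dimethyl){[(2E)-2-methyl-4-[(1S,5S)-2,2,4-trimethyl-5-[(tributylstannyl)methoxy]cyclohex-3-en-1-yl]but-2-en-1-yl]oxy}silane | CC(C)(C)[Si](C)(C)OC/C(C)=C/C[C@H]1C[C@H](OC[Sn](CCCC)(CCCC)CCCC)C(C)=CC1(C)C | intermediate
27 | ({[(1S,5S)-5-[(2E)-4-{[tert-butyl(dimethyl)silyl]oxy}-3-methylbut-2-en-1-yl]-2,4,4-trimethylcyclohex-2-en-1-yl]oxy}methyl)lithium | CC(C)(C)[Si](C)(C)OC/C(C)=C/C[C@H]1C[C@H](OC[Li])C(C)=CC1(C)C | intermediate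
28 | {(1S,5R)-5-[(2E)-4-{[tert-butyl(dimethyl)silyl]oxy}-3-methylbut-2-en-1-yl]-2,6,6-trimethylcyclohex-2-en-1-yl}methanol (2',6'-trans in carotenoid numbering) | CC(C)(C)[Si](C)(C)OC/C(C)=C/C[C@H]1CC=C(C)[C@H](CO)C1(C)C | intermediate
29 | 5-({[(1S,5R)-5-[(2E)-4-{[tert-butyl(dimethyl)silyl]oxy}-3-methylbut-2-en-1-yl]-2,6,6-trimethylcyclohex-2-en-1-yl]methyl}sulfanyl)-1-phenyl-1H-tetrazole | CC(C)(C)[Si](C)(C)OC/C(C)=C/C[C@H]1CC=C(C)[C@H](CSc2nnnn2-c2ccccc2)C1(C)C | intermediate
30 | 5-({[(1S,5R)-5-[(2E)-4-{[tert-butyl(dimethyl)silyl]oxy}-3-methylbut-2-en-1-yl]-2,6,6-trimethylcyclohex-2-en-1-yl]methyl}sulfonyl)-1-phenyl-1H-tetrazole (right sulfone) | CC(C)(C)[Si](C)(C)OC/C(C)=C/C[C@H]1CC=C(C)[C@H](CS(=O)(=O)c2nnnn2-c2ccccc2)C1(C)C | intermediate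
31 | crocetindial, (2E,4E,6E,8E,10E,12E,14E)-2,6,11,15-tetramethylhexadeca-2,4,6,8,10,12,14-heptaenedial | O=C/C(C)=C/C=C/C(C)=C/C=C/C=C(C)/C=C/C=C(C)/C=O | starting material
32 | potassium salt of the C7 carbanion of 17 | CC(C)=CC[C@H]1CC=C(C)[C@@H]([CH-]S(=O)(=O)c2nnnn2-c2ccccc2)C1(C)C.[K+] | intermediate
33 | (2E,4E,6E,8E,10E,12E,14E,16E)-2,6,11,15-tetramethyl-17-[(1R,5S)-2,6,6-trimethyl-5-(3-methylbut-2-en-1-yl)cyclohex-2-en-1-yl]heptadeca-2,4,6,8,10,12,14,16-octaenal (C30 aldehyde) | CC(C)=CC[C@H]1CC=C(C)[C@@H](/C=C/C(C)=C/C=C/C(C)=C/C=C/C=C(C)/C=C/C=C(C)/C=O)C1(C)C | intermediate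
34 | potassium salt of the C7' carbanion of 30 | CC(C)(C)[Si](C)(C)OC/C(C)=C/C[C@H]1CC=C(C)[C@H]([CH-]S(=O)(=O)c2nnnn2-c2ccccc2)C1(C)C.[K+] | intermediate
35 | tert-butyldimethylsilyl ether of the target, (2S,6R,2'R,6'S)-2'-[(2E)-4-{[tert-butyl(dimethyl)silyl]oxy}-3-methylbut-2-en-1-yl]-2-(3-methylbut-2-en-1-yl)-ε,ε-carotene | CC(C)=CC[C@H]1CC=C(C)[C@@H](/C=C/C(C)=C/C=C/C(C)=C/C=C/C=C(C)/C=C/C=C(C)/C=C/[C@H]2C(C)=CC[C@H](C/C=C(\C)CO[Si](C)(C)C(C)(C)C)C2(C)C)C1(C)C | intermediate
36 | (2S,6R,2'R,6'S)-2-(3-methylbut-2-en-1-yl)-2'-[(2E)-4-hydroxy-3-methylbut-2-en-1-yl]-ε,ε-carotene (all-E) | CC(C)=CC[C@H]1CC=C(C)[C@@H](/C=C/C(C)=C/C=C/C(C)=C/C=C/C=C(C)/C=C/C=C(C)/C=C/[C@H]2C(C)=CC[C@H](C/C=C(\C)CO)C2(C)C)C1(C)C | target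

## Step count and least certain steps

Total: 24 steps. Longest linear sequence: 17 steps (steps 1–4, 12–22, 23, 24).

**Step 23 (key step).** The first stage is the most likely to fall short, through over-olefination to the symmetrical bis-adduct together with incomplete conversion. The two aldehyde groups of 31 differ little in reactivity, and 31 dissolves poorly in cold THF, so the more soluble mono-adduct competes for the carbanion. Incomplete E selectivity with a conjugated aldehyde is a second risk, but a matter of conditions (iodine equilibration, as noted in the step). Fallback: differentiate the two chain ends by protection instead of stoichiometry. It sets out from 31 and 17 and comes back at 33. Crocetindial 31 is converted with one equivalent of HC(OMe)3 and pyridinium p-toluenesulfonate in MeOH/CH2Cl2 into its mono(dimethyl acetal) F1; bis-acetal and unchanged 31 are recycled. Metallated 17 is olefinated 1:1 with F1 to give the C30 acetal F2, which has no second aldehyde. Dilute aqueous acid (pyridinium p-toluenesulfonate, acetone/H2O) releases 33, which is then purified before the olefination with 30.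

**Step 3.** Addition to a β-carbon next to the quaternary centre may be slow, so that protodeboronation of the vinyl reagent outruns carbometallation and the enantioselectivity falls below what the later diastereomer separations can absorb. Fallback: racemic addition followed by enzymatic resolution. It sets out from 4 and comes back at 6. CH2=CHMgBr with catalytic CuBr·SMe2 and Me3SiCl in THF at −78 °C, then dilute acid, gives racemic enone F3. Luche reduction gives the racemic cis alcohol F4. Lipase-catalysed acylation with vinyl acetate (Burkholderia cepacia lipase) is expected, by the empirical rule for secondary alcohols, to acylate the (1R)-enantiomer to acetate F5, while the slower enantiomer of F4 stays behind and is removed. Methanolysis of F5 (K2CO3, MeOH) gives 6.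

**Step 9.** The lithiomethyl ether may be diverted to a [1,2]-shift or to simple protonation. The [2,3] transition state needs the C–O bond pseudoaxial, and in the cis series this places the C2 side chain axial next to the gem-dimethyl group and on the face where the new bond forms. Step 20 is the same reaction on the trans isomer, whose reactive conformer is unstrained, and is judged the safer of the two. Fallback: a neutral, thermal [2,3]-shift of an amide acetal in place of the carbanion. It sets out from 6, replaces steps 5 to 9 and comes back at 14. Heating 6 with Me2NCH(OMe)2 in xylene at 140 °C with removal of methanol gives the cis β,γ-unsaturated amide F6. 9-BBN–H then NaOH/H2O2 gives the hydroxyethyl amide F7, and Dess–Martin oxidation gives the aldehyde F8. The isopropylidene ylide, added to the aldehyde at −78 °C so that the amide α-hydrogen is not exposed to excess base, gives the prenyl amide F9. LiEt3BH in THF reduces F9 to 14.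

**Step 12.** The allylic alkoxyphosphonium ion may ionise or eliminate, giving loss of stereochemical fidelity (ester with retention) or the diene instead of clean inversion. Fallback: set the trans carbinol by reagent control instead of inversion. It sets out from 5 and comes back at 19, replacing steps 4, 12 and 13 for the right-hand branch, and makes no new compound. Corey–Bakshi–Shibata reduction of 5 with the (R)-methyl oxazaborolidine and catecholborane is expected, with the alkene side as the large group, to give the (1S)-alcohol against the substrate bias; the minor cis isomer 6 is separated and used in the left branch.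

**Step 10 (and the same reaction in step 21).** Substitution at the β-branched, neopentyl-like C7 may be slow, so that the Mitsunobu betaine is consumed by the acidic thiol before the alcohol is displaced and conversion stalls. Fallback: activation and displacement in two separate steps. It sets out from 14 and comes back at 16. I2, PPh3 and imidazole in CH2Cl2 give the iodide F10, which is displaced by 15 with K2CO3 in DMF at 50 °C to give 16.

## Further compounds

F1 | step 23 | (2E,4E,6E,8E,10E,12E,14E)-16,16-dimethoxy-2,6,11,15-tetramethylhexadeca-2,4,6,8,10,12,14-heptaenal | COC(OC)/C(C)=C/C=C/C(C)=C/C=C/C=C(C)/C=C/C=C(C)/C=O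
F2 | step 23 | dimethyl acetal of C30 aldehyde 33 | CC(C)=CC[C@H]1CC=C(C)[C@@H](/C=C/C(C)=C/C=C/C(C)=C/C=C/C=C(C)/C=C/C=C(C)/C(OC)OC)C1(C)C
F3 | step 3 | (±)-5-ethenyl-2,4,4-trimethylcyclohex-2-en-1-one (racemate, both enantiomers written) | C=C[C@H]1CC(=O)C(C)=CC1(C)C.C=C[C@@H]1CC(=O)C(C)=CC1(C)C
F4 | step 3 | (±)-cis-5-ethenyl-2,4,4-trimethylcyclohex-2-en-1-ol (racemate, both enantiomers written) | C=C[C@H]1C[C@@H](O)C(C)=CC1(C)C.C=C[C@@H]1C[C@H](O)C(C)=CC1(C)C
F5 | step 3 | (1R,5R)-5-ethenyl-2,4,4-trimethylcyclohex-2-en-1-yl acetate | C=C[C@H]1C[C@@H](OC(C)=O)C(C)=CC1(C)C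
F6 | step 9 | (1R,5R)-5-ethenyl-N,N,2,6,6-pentamethylcyclohex-2-ene-1-carboxamide | C=C[C@H]1CC=C(C)[C@@H](C(=O)N(C)C)C1(C)C
F7 | step 9 | (1R,5R)-5-(2-hydroxyethyl)-N,N,2,6,6-pentamethylcyclohex-2-ene-1-carboxamide | OCC[C@H]1CC=C(C)[C@@H](C(=O)N(C)C)C1(C)C
F8 | step 9 | (1R,5R)-N,N,2,6,6-pentamethyl-5-(2-oxoethyl)cyclohex-2-ene-1-carboxamide | O=CC[C@H]1CC=C(C)[C@@H](C(=O)N(C)C)C1(C)C
F9 | step 9 | (1R,5S)-N,N,2,6,6-pentamethyl-5-(3-methylbut-2-en-1-yl)cyclohex-2-ene-1-carboxamide | CC(C)=CC[C@H]1CC=C(C)[C@@H](C(=O)N(C)C)C1(C)C
F0 | step 12 | none | none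
F10 | step 10 | (4S,6R)-6-(iodomethyl)-1,5,5-trimethyl-4-(3-methylbut-2-en-1-yl)cyclohex-1-ene | CC(C)=CC[C@H]1CC=C(C)[C@@H](CI)C1(C)C
A1 | alternative 1 | 1,1,3,3-tetrabromopropan-2-one | BrC(Br)C(=O)C(Br)Br
A2 | alternative 1 | 5,5-dimethylcyclopenta-1,3-diene | CC1(C)C=CC=C1
A3 | alternative 1 | meso-8,8-dimethylbicyclo[3.2.1]oct-6-en-3-one | O=C1C[C@@H]2C=C[C@H](C1)C2(C)C
A4 | alternative 2 | (R)-limonene | CC1=CC[C@@H](CC1)C(C)=C
A5 | alternative 2 | (3E,5E,9R)-6,10-dimethyl-9-[2-(pivaloyloxy)ethyl]undeca-3,5,10-trien-2-one | CC(=O)/C=C/C=C(C)/CC[C@H](CCOC(=O)C(C)(C)C)C(C)=C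
A6 | alternative 2 | (E)-4-[cis-2,6,6-trimethyl-5-(2-pivaloyloxyethyl)cyclohex-2-en-1-yl]but-3-en-2-one | CC(C)(C)C(=O)OCC[C@H]1CC=C(C)[C@@H](/C=C/C(C)=O)C1(C)C
A7 | alternative 3 | 2-methylpropanal (isobutyraldehyde) | CC(C)C=O
A8 | alternative 3 | (E)-7-[(4-methoxybenzyl)oxy]hept-4-en-3-one | CCC(=O)/C=C/CCOCc1ccc(OC)cc1
A9 | alternative 3 | (5S)-5-{2-[(4-methoxybenzyl)oxy]ethyl}-2,4,4-trimethylcyclohex-2-en-1-one | O=C1C(C)=CC(C)(C)[C@@H](CCOCc2ccc(OC)cc2)C1
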